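In a one-step world a substrate falls by one constant; this flask has several steps, and I want to reduce them to one.

left-handed substrate 2.0 M; gas 200 mM (held); free catalyst 10 mM; racemization catalyst 40 mM; right-handed substrate 2.0 M; time 15 h

    partner + free catalyst + left-handed substrate → free catalyst + left-handed product (k1 = 0.022 M⁻² s⁻¹)
    partner + free catalyst + right-handed substrate → free catalyst + right-handed product (k2 = 0.0024 M⁻² s⁻¹)
    left-handed substrate + racemization catalyst ⇌ right-handed substrate + racemization catalyst, rate k3*[racemization catalyst]*[left-handed substrate] forward; the back reaction follows from the equilibrium constant (k3 = 0.0063 M⁻¹ s⁻¹)
    partner → decomposed reagent (k4 = 3.9 × 10⁻⁵ s⁻¹)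
    gas ⇌ partner, rate k5*(csat - [partner]) (k5 = 0.0032 s⁻¹, csat = 200 mM)

- free catalyst is single-handed; left-handed substrate and right-handed substrate are mirror images of each other, charged as a racemate, each of them at the stated concentration
- at the start none of partner is dissolved
- the reaction counts as stopped when no species that holds the left-handed substrate and right-handed substrate together changes by six tenths of a point or more over the second half of the time
- run time (flask): 15 h

* which holds at 15 h: what has brought the reaction to rest, or that it has not come to rest (it is still moving / all of the left-handed substrate has reacted / no working catalyst is left / forward and back rates have come level)
* amount of left-handed product at 15 h, in percent of the left-handed substrate and right-handed substrate together charged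
* amount of right-handed substrate at 15 h, in percent of the left-handed substrate and right-handed substrate together charged

With free catalyst, the constant of left-handed substrate is 9.17 times that of right-handed substrate. At equal levels, 90.2% of the product is then left-handed, yet left-handed substrate is 50.0% of the charge.

I clear this with two half-lives. The forward turning of left-handed substrate into right-handed substrate has a half-life of 0.764 h, shorter than the 4.38 h half-life of left-handed substrate reacting with partner held at its saturation concentration. So I treat both forms as level, in one pool c charged at 4.00 M. Partner adjusts within 5.21 min, much shorter than the run, so I set its supply equal to its use. The pool then follows a Michaelis form, which integrates in closed form: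

−dc/dt = V·c/(K + c)

K·ln(c_start/c) + c_start − c = V·t

Here V, the transfer coefficient times the saturation concentration, is 2.30 M h⁻¹. K is 26.5 M: the decomposition constant plus the transfer coefficient, over the mean of the two substrate constants times the free catalyst, the pool's half-saturation level. It exceeds the charge, so the decay is nearly pseudo-first-order. V·t is 34.6 M. I solve in two passes:

first pass: c = c_start·exp(−V·t/K) = 1.09 M

second pass: c = c_start·exp(−(V·t − c_start + c)/K) = 1.21 M

The pool still falls at 0.100 M h⁻¹, so I say it is still moving, with right-handed substrate at 15.2% and left-handed product at 62.8%.

The forecast answers: it is still moving, with left-handed product at 61.3% and right-handed substrate at 16.3%, on the ground that “this is a dynamic kinetic resolution”. Its left-handed product lies below my figure and its right-handed substrate above mine.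

The flask gives: it is still moving, with left-handed product at 61.4%, below my figure, and right-handed substrate at 16.3%. The neighbour flask holds 0.0025 M of free catalyst, a quarter of the recipe, so its K is 106 M. The two passes put its pool at 2.89 M, then 2.92 M. That puts right-handed substrate at 36.5% and left-handed product at 24.4%. The neighbour flask reads right-handed substrate at 37.0% and left-handed product at 24.1%.

All constants are those of an exercise; the flask was simulated.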